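In a one-step world each half-life halves X, so the count of half-lives lived through tells what remains.

| setting | elm | birch | noon | winter |
|---|---|---|---|---|
| X | 0.10 M | 0.10 M | 0.10 M | 0.10 M |
| J | 0.055 M | 0.083 M | 0.100 M | 0.130 M |
| remark | run made earlier | run made earlier |  |  |
| time |  |  | 3.0 d | 3.0 d |

| run | time / d | L / % | D / % | X / % | Q / % | Z / % |
|---|---|---|---|---|---|---|
| elm | 0.250 | 3 | 0 | 83 | 4 | 1 |
| elm | 0.417 | 2 | 2 | 76 | 6 | 4 |
| elm | 0.833 | 8 | 0 | 63 | 12 | 11 |
| elm | 1.67 | 11 | 1 | 42 | 26 | 12 |
| elm | 3.00 | 13 | 5 | 28 | 35 | 18 |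
| birch | 0.625 | 4 | 0 | 60 | 15 | 8 |
| birch | 1.25 | 6 | 1 | 41 | 29 | 10 |
| birch | 1.67 | 13 | 4 | 30 | 36 | 13 |
| birch | 2.50 | 9 | 2 | 23 | 43 | 12 |
| birch | 3.00 | 10 | 3 | 19 | 48 | 16 |

(scatter of a reading: 1.5 percentage points)

- the numbers in the tables scatter with a standard deviation of 1.5 percentage points
- a reading of Q is of its free form alone

1. which of these there is most of at the end, counted by the X in it, noon (X / Z / Q / L)
2. which of these there is most of at the end, counted by the X in it, winter (X / Z / Q / L)
3. how much there is at the end of the one of these that leads, in percent of the X charged: noon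
4. how much there is at the end of the one of these that leads, in percent of the X charged: winter

The same count can be read from the end readings here. At 3.00 d, elm holds 28 % of its X and has lived 1.84 half-lives, while birch holds 19 % and has lived 2.40. Both readings carry the scatter. A straight line in charged [J] through these two runs is an empirical interpolation, not a proof of two routes, and it splits the count into a J-free part of 0.738 half-lives, plus the J gain, the half-lives added per unit of charged [J] with X charge and time held, 20.0 M⁻¹.

The ladder runs from fast to slow. Z and L keep a steady ratio in the readings, 1.38 in elm and 1.60 in birch at the last point, so they read as one pool. Next comes the J part of the loss of X, with a half-life averaged over the run, taken from the line, of 1.50 d in noon and 1.16 d in winter. The J-free part follows at 4.07 d, slower than either. Along the line my own reckoning gives noon 2.74 half-lives and winter 3.33, leaving 15.0 % and 9.94 % of X. The J part makes up 73.0 % of the noon count and 77.9 % of the winter count. The count follows X and gives neither the leader nor an amount of Q. The leader comes from the Q readings: at the last point Q reads above X in elm and in birch, and higher in birch than in elm, so Q should lead both flasks.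

The forecast supplies the amounts: Q at 56 % in noon and Q at 65 % in winter, having found the loss to Z, L and D “so this route is independent of J”.

Q leads noon at 54.2 % and winter at 63.3 %.

    X ⇌ L (K = 2.20, k = 2.90 × 10⁻⁶ s⁻¹)
    E ⇌ Q (K = 25.0, k = 2.30 × 10⁻⁵ s⁻¹)
    L ⇌ Z (K = 1.50, k = 2.30 × 10⁻⁴ s⁻¹)
    L ⇌ D (K = 0.350, k = 7.50 × 10⁻⁶ s⁻¹)
    X + J ⇌ E (K = 28.0 M⁻¹, k = 1.10 × 10⁻⁴ M⁻¹ s⁻¹)
    J → G (k = 1.20 × 10⁻⁸ s⁻¹)

The X left in noon, 14.4 %, and in winter, 9.27 %, are counts of 2.80 and 3.43 half-lives, against the reckoned 2.74 and 3.33. Winter still holds 47 % of its J. A neighbour flask is winter with 0.033 M of J, and its count comes to 1.40, leaving 37.9 % of X. It ends with 35 % of X, and X leads there, over Q at 22.2 %.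

The readings are simulated with constants of no real substance, and the scatter is random.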